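1. I start from the leftover. The south-west run goes flat with about 35.0% of the Ek as Ry, as read, so 65.0% of the Ek charged stands somewhere I cannot see.

| flask | Ek | Wa | Aj | temperature | remark | time |
|---|---|---|---|---|---|---|
| north | 0.050 M | 0.050 M | 0.015 M | 75 °C | run made earlier |  |
| south-west | 0.050 M | 0.050 M | 0.010 M | 90 °C | run made earlier |  |
| south-east | 0.050 M | 0.050 M | 0.022 M | 75 °C | run made earlier |  |
| cedar | 0.050 M (fed, over 2.0 min) | 0.0500 M | 0.0150 M | 90 °C | all else is in the flask from the start; the feed brings no volume worth counting | 3.0 min |
| maple | 0.050 M | 0.0500 M (in portions, 3, over 2.0 min) | 0.0150 M | 90 °C | first portion at the start, last at 2.0 min | 3.0 min |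
| larch | 0.050 M | 0.0500 M | 0.0150 M |  | everything together at the start at 50 °C, warmed to 90 °C at 2.0 min | 3.0 min |
| birch | 0.050 M | 0.0500 M (fed, over 2.0 min) | 0.0150 M | 90 °C | all else is in the flask from the start; the feed brings no volume worth counting | 3.0 min |
| ash | 0.050 M (fed, over 2.0 min) | 0.0500 M | 0.0150 M |  | the addition at 50 °C, then warmed to 90 °C; the feed brings no volume worth counting | 3.0 min |

| run | time / min | Ry / % |
|---|---|---|
| north | 0.667 | 22 |
| north | 1.33 | 34 |
| north | 2.00 | 35 |
| north | 3.00 | 38 |
| north | 4.00 | 33 |
| south-west | 0.250 | 21 |
| south-west | 0.500 | 27 |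
| south-west | 1.00 | 33 |
| south-west | 2.00 | 35 |
| south-west | 4.00 | 35 |
| south-east | 0.500 | 21 |
| south-east | 1.00 | 26 |
| south-east | 2.00 | 34 |
| south-east | 4.00 | 38 |
| south-east | 8.00 | 37 |

(standard deviation of a reading: 1.5 percentage points)

* which flask leads in amount of Ry, in percent of the Ek charged ("all alike" within 1.5 percentage points) (cedar / maple / larch / birch / ash / all alike)
* how much Ry is there at the end, in percent of the Ek charged: cedar
* how much Ry is there at the end, in percent of the Ek charged: maple
* how much Ry is there at the end, in percent of the Ek charged: larch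
* how much Ry is there at the end, in percent of the Ek charged: birch
* how much Ry is there at the end, in percent of the Ek charged: ash

2. I read this as a race: Ek leaves by Ry and by other roads. My doubt is that a balance between Ek, Wa and Ry would look just as flat, and these readings cannot tell the two apart. But a balance forgets the recipe and a race does not, so I commit to the race and look hardest at the flasks where Wa comes late.

3. In this race I expect the share of Ek going to Ry, the selectivity, to follow the Wa it meets. So I reckon the offer: the amount of Wa already in the flask, per Ek charged, averaged over the run. For maple and birch alike it is 0.667, which gives Ry near 23.3%. For cedar, larch and ash, with Wa in from the start, the offer is 1.00.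

4. The objection is time. The south-west run had nearly all of its flat value by 1.00 min, so Ek may not wait out the whole run. Averaged over the addition time alone, the offer is 0.500, and Ry is 17.5%. I cannot remove this doubt, so for maple and birch I keep the range from 17.5% to 23.3%.

5. A second objection concerns cedar, larch and ash, which have 1.00 min left at 90 °C after the addition or the cold hold. That is the time the south-west run needed, so I expect them slightly under 35.0%, and I cannot rank them.

6. The forecast says all alike: cedar 35.5%, maple 35.3%, larch 35.3%, birch 35.5%, ash 35%, on the ground that “The order of addition is therefore forgotten”. For maple and birch it stands higher than my range.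

7. The flasks give: larch leads, with cedar 33.4%, maple 20.8%, larch 35.0%, birch 22.8%, ash 33.5%.

    Ek + Wa → Ry (k = 0.439 M⁻¹ s⁻¹, Ea = 43.0 kJ mol⁻¹)
    Ek + Wa → Kj, rate k2*[Ek] as long as [Wa] is above zero (k = 0.00350 s⁻¹, Ea = 104 kJ mol⁻¹)
    Ek + Ry → Ez (k = 0.392 M⁻¹ s⁻¹, Ea = 47.0 kJ mol⁻¹)
    Ek + Aj → Vo (k = 0.911 M⁻¹ s⁻¹, Ea = 42.0 kJ mol⁻¹)
    (constants at 90 °C)

Maple ends at 0.594 of the flat value, which is less than its offer and more than the lower figure. The neighbour of maple charged with 0.085 M of Ek has 0.588 equiv of Wa, so its offer is 0.392 and the reckoning runs from 10.3% to 13.7%. That neighbour ends with Ry at 9.92%, slightly under the low end.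

All runs are calculated on assumed constants, and the scatter is random.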